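The back run of links, 0.0441 min⁻¹, is faster than ring closure, 0.021 min⁻¹, so as a rough model I treat links and free first end groups as one pool held in balance, a pre-equilibrium. Rings form from the free part of that pool and use up second end groups. I drop the side-product step, which at 0.002580 min⁻¹ per link in maple is slower than the back run.

| flask | first end groups | second end groups | time |
|---|---|---|---|
| maple | 6.0 mM | 19.0 mM | 2.0 h |
| larch | 8.0 mM | 19.0 mM | 2.0 h |
| oak | 12 mM | 19.0 mM | 2.0 h |
| elm | 20 mM | 19.0 mM | 2.0 h |
| ash | 30 mM | 19.0 mM | 2.0 h |

- [links] at the end for maple, larch, oak, elm, ash, in this order
- how the row runs (falls all the way / falls, then rises / rises all the way / rises, then falls / hardly changes)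

- a species is counted by the first end groups in it: one side product counts as two
- "hardly changes" means that all values lie within two and a half points (for a concentration: within two and a half percent of the largest)
- run time (maple): 2.0 h

The quantity I carry is the holding ratio h, the links standing per free first end group in balance, with second end groups as charged. I bracket maple between two extreme versions.

In the first version, second end groups stay at their charge:

h = 22 L mol⁻¹ × 19.0 mM = 0.418

pool left, f = exp(−k₂t/(1 + h)) = 0.169

links = 0.299 mM

In the second version, I put that answer back and hold second end groups at their end level from the start:

second end groups = 14.0 mM, so h′ = 0.308

pool left, f′ = 0.146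

links = 0.206 mM

Second end groups fall during the run, so I expect maple to end between these two values.

Taking the same f′ for each flask, I estimate that links across the row go roughly as the charge of first end groups times the second end groups left. Against maple, that product gives 1.17 for larch, 1.26 for oak and 0.460 for elm. With f′, the pool in ash loses 25.6 mM, more than its charge of second end groups, so I expect its links to drain by the back run. I expect the row to rise, then fall.

The forecast gives 0.29 mM, 0.32 mM, 0.34 mM, 0.09 mM and 0.03 mM, shape rises, then falls, saying “it grows slightly with loading while second end groups stay in excess”.

The simulation gives 0.286 mM, 0.335 mM, 0.370 mM, 0.205 mM and 0.0345 mM, shape rises, then falls.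

    first end groups + links → side product (k1 = 0.43 L mol⁻¹ min⁻¹)
    first end groups + second end groups → rings, rate k2*[first end groups] as long as [second end groups] is above zero (k2 = 0.021 min⁻¹)
    first end groups + second end groups ⇌ links (K3 = 22 L mol⁻¹, k3 = 0.97 L mol⁻¹ min⁻¹)

At the end of maple, h times the fraction of second end groups left gives 0.301, while links over first end groups read 0.453. In oak the same product is 0.186 against a reading of 0.307, so at the end links in maple and oak stand above balance. The back run and ring closure act together in removing links: maple ends at 1.47 mM with ring closure left out and at 2.39 mM with the back run left out, against 0.286 mM with both in place.

The numbers of this flask were drawn at random within sensible limits; no experiment stands behind them.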